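## Retrosynthetic overview

1. Numbering: chromene locants (O-1, C-2, C-3, C-4, C-4a, C-5 to C-8, C-8a); ring A is the carbocycle, ring B the dihydropyranone. Ring B is opened at O-1–C-8a, and ring A is cut [3+3] at C-6–C-7 and C-4a–C-8a, giving α-cyano acid chloride 13 and bis(silyloxy)diene 27.
2. Enabling feature: in ring A the quaternary C-8 lies between two carboxyl-level carbons (ketone C-7 and enol-ether carbon C-8a), while C-6/C-5/C-4a form an enolised 1,3-diketone. C-8a carries the ring-B oxygen, so it can enter as a nitrile whose nitrogen is later displaced by the C-2 hydroxyl.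
3. Fragment 13: (S)-lavandulol by auxiliary-controlled alkylation, then alkylation of tert-butyl cyanoacetate and a catalytic asymmetric prenylation that sets C-8.
4. Fragment 27: syn-aldol methyl ketone 19 (sets C-2 and C-3) is acylated by the hemiester 22 from desymmetrised 3-propylglutaric anhydride (sets the side-chain centre).
5. Ring order: ring A first, then ring B, both in the last step, which delivers the target without protecting-group steps afterwards.

Key step: step 17

Remark: both antipodes (or pseudoenantiomers) of the catalysts of steps 6 and 13 are available; it is assumed that the form giving the stated configuration is identified on model substrates and used.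

## Route

Step 1
Reactants: 1 (4S)-4-benzyl-1,3-oxazolidin-2-one; 2 3-methylbut-2-enoyl chloride
Product: 3 (4S)-4-benzyl-3-(3-methylbut-2-enoyl)-1,3-oxazolidin-2-one
Conditions: n-BuLi, THF, −78 °C; then 2, −78 → 0 °C
Reagents that add atoms: none
Why: N-acylation of the lithiated oxazolidinone by an acid chloride (imide formation); no stereocentre is touched.

Step 2
Reactants: 3; 4 1-bromo-3-methylbut-2-ene (prenyl bromide)
Product: 5 (4S)-4-benzyl-3-[(2S)-5-methyl-2-(prop-1-en-2-yl)hex-4-enoyl]-1,3-oxazolidin-2-one
Conditions: NaN(SiMe3)2, THF, −78 °C; then 4, −78 → −40 °C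
Reagents that add atoms: none
Why: Auxiliary-controlled deconjugative α-alkylation of the chelated sodium dienolate (Evans alkylation); prenyl bromide attacks the α-carbon on the face opposite the benzyl group, which should set the (2S) centre that becomes the lavandulyl stereocentre.

Step 3
Reactants: 5
Product: 6 (2S)-5-methyl-2-(prop-1-en-2-yl)hex-4-en-1-ol ((S)-lavandulol)
Conditions: LiBH4, MeOH (1 equiv), Et2O, 0 °C
Reagents that add atoms: none
Why: Reductive cleavage of the N-acyl oxazolidinone to the primary alcohol; the β,γ-alkene and the stereocentre are not affected and the auxiliary is recovered.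

Step 4
Reactants: 6
Product: 7 (3S)-3-(iodomethyl)-2,6-dimethylhepta-1,5-diene
Conditions: PPh3, iodine, imidazole, CH2Cl2, 0 °C
Reagents that add atoms: iodine, [I][I]
Why: Appel-type iodination by SN2 displacement at the primary carbon; the adjacent stereocentre is not involved.

Step 5
Reactants: 7; 8 tert-butyl 2-cyanoacetate
Product: 9 tert-butyl (4R)-2-cyano-7-methyl-4-(prop-1-en-2-yl)oct-6-enoate (both C-2 epimers)
Conditions: 8 (3 equiv), NaH, DMF, 0 → 45 °C
Reagents that add atoms: none
Why: SN2 C-alkylation of the soft, weakly basic cyanoacetate anion, which should disfavour E2; the excess of 8 suppresses dialkylation, and the uncontrolled C-2 centre is erased in step 6.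

Step 6
Reactants: 9; 4 1-bromo-3-methylbut-2-ene
Product: 10 tert-butyl (2R,4R)-2-cyano-7-methyl-2-(3-methylbut-2-en-1-yl)-4-(prop-1-en-2-yl)oct-6-enoate
Conditions: C2-symmetric N-spiro bis(binaphthyl)ammonium bromide bearing 3,4,5-trifluorophenyl groups at the 3,3′-positions (2 mol%), 50% aq. KOH, toluene, −40 °C
Reagents that add atoms: none
Why: Enantioface-selective phase-transfer alkylation of an α-alkyl cyanoacetate; the chiral ammonium enolate ion pair should shield one face so that prenylation sets the quaternary (2R) centre under catalyst control, and any minor C-2 epimer is a diastereomer and can be removed.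

Step 7
Reactants: 10
Product: 12 (2R,4R)-2-cyano-7-methyl-2-(3-methylbut-2-en-1-yl)-4-(prop-1-en-2-yl)oct-6-enoic acid, via trimethylsilyl ester 11 (not isolated)
Conditions: Me3SiOTf, 2,6-lutidine, CH2Cl2, 0 °C; then aq. citric acid
Reagents that add atoms: none
Why: Silyl-triflate-mediated cleavage of the tert-butyl ester (loss of isobutene) under buffered aprotic conditions, which avoids the protic acid that would lactonise the acid onto a prenyl group.

Step 8
Reactants: 12
Product: 13 (2R,4R)-2-cyano-7-methyl-2-(3-methylbut-2-en-1-yl)-4-(prop-1-en-2-yl)oct-6-enoyl chloride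
Conditions: 1-chloro-N,N,2-trimethylprop-1-en-1-amine, CH2Cl2, 0 → 25 °C; used crude
Reagents that add atoms: 1-chloro-N,N,2-trimethylprop-1-en-1-amine, CC(C)=C(Cl)N(C)C
Why: Acid chloride formation with an α-chloroenamine under neutral conditions; no HCl is released, so the three alkenes are safe, and the quaternary α-carbon cannot form a ketene.

Step 9
Reactants: 14 (4S)-4-benzyl-3-propanoyl-1,3-oxazolidin-2-one; 15 acetaldehyde
Product: 16 (4S)-4-benzyl-3-[(2S,3R)-3-hydroxy-2-methylbutanoyl]-1,3-oxazolidin-2-one
Conditions: Bu2BOTf, iPr2NEt, CH2Cl2, −78 → 0 °C; then H2O2, MeOH, pH 7 buffer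
Reagents that add atoms: none
Why: Boron-mediated Evans syn aldol; the (Z)-boron enolate reacts through a chair Zimmerman–Traxler transition state on the face opposite the benzyl group, which should set the (2S,3R) syn pair that becomes C-3 and C-2.

Step 10
Reactants: 16
Product: 17 (2S,3R)-3-hydroxy-N-methoxy-N,2-dimethylbutanamide
Conditions: MeNH(OMe)·HCl, AlMe3, CH2Cl2, −20 → 0 °C
Reagents that add atoms: N,O-dimethylhydroxylamine hydrochloride, CNOC.Cl
Why: Aluminium-amide transamidation of the imide to the Weinreb amide, assisted by the free β-hydroxyl; neither stereocentre is enolised.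

Step 11
Reactants: 17
Product: 18 (2S,3R)-N-methoxy-N,2-dimethyl-3-[(triethylsilyl)oxy]butanamide
Conditions: Et3SiCl, imidazole, CH2Cl2, 0 → 25 °C
Reagents that add atoms: chlorotriethylsilane, CC[Si](Cl)(CC)CC
Why: Silylation of the secondary alcohol; the triethylsilyl ether is stable to the bases used later and is removed by fluoride in step 17.

Step 12
Reactants: 18
Product: 19 (3S,4R)-3-methyl-4-[(triethylsilyl)oxy]pentan-2-one
Conditions: MeMgBr, THF, 0 °C
Reagents that add atoms: methylmagnesium bromide, C[Mg]Br
Why: Grignard addition to a Weinreb amide, which stops at the ketone through the chelated tetrahedral intermediate, so the α-centre is not exposed to base as a ketone.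

Step 13
Reactants: 20 4-propyloxane-2,6-dione (3-propylglutaric anhydride); 21 benzyl alcohol
Product: 22 (3S)-3-[2-(benzyloxy)-2-oxoethyl]hexanoic acid
Conditions: cinchona-alkaloid-derived bifunctional thiourea catalyst (10 mol%), 21 (1.5 equiv), methyl tert-butyl ether, −20 °C
Reagents that add atoms: none
Why: Organocatalytic enantioselective alcoholysis (desymmetrisation) of a prochiral cyclic anhydride; the general-base and hydrogen-bonding catalyst should select one of the two enantiotopic carbonyl groups and so set the side-chain centre.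

Step 14
Reactants: 22; 19
Product: 24 benzyl (3S,8S,9R)-8-methyl-5,7-dioxo-3-propyl-9-[(triethylsilyl)oxy]decanoate, via acyl imidazolide 23 (not isolated)
Conditions: 22, 1,1′-carbonyldiimidazole, THF, 25 °C; separately 19, LiN(SiMe3)2 (2.1 equiv), THF, −78 °C; then 23, −78 → −30 °C; aq. NH4Cl
Reagents that add atoms: none
Why: Crossed Claisen-type C-acylation of the kinetic methyl-side lithium enolate of 19 by the acyl imidazolide; the second equivalent of base deprotonates the 1,3-diketone as it forms, which keeps the α-methyl centre from enolising.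

Step 15
Reactants: 24
Product: 25 (3S,8S,9R)-8-methyl-5,7-dioxo-3-propyl-9-[(triethylsilyl)oxy]decanoic acid
Conditions: H2 (1 atm), 10% Pd/C, EtOAc, 25 °C
Reagents that add atoms: none
Why: Hydrogenolysis of the benzyl ester, done here because this fragment has no alkene; the silyl ether and the diketone should survive in a non-protic solvent.

Step 16
Reactants: 25
Product: 27 trimethylsilyl (3R,8S,9R)-8-methyl-3-propyl-9-[(triethylsilyl)oxy]-5,7-bis[(trimethylsilyl)oxy]deca-4,6-dienoate (double-bond isomers), via mono(silyl enol ether) trimethylsilyl ester 26 (not isolated)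
Conditions: Me3SiCl (2.3 equiv), Et3N, CH2Cl2, 25 °C; then LiN(iPr)2 (1.2 equiv), Me3SiCl, THF, −78 °C; filtered under argon, used crude
Reagents that add atoms: chlorotrimethylsilane, C[Si](C)(C)Cl
Why: Formation of a 1,3-bis(silyloxy)-1,3-diene from a 1,3-diketone (O-silylation, then kinetic deprotonation and O-silylation); LiN(iPr)2 should remove a proton from the unhindered CH2 next to the propyl-bearing carbon rather than from the methine carrying the methyl group, so the C-3 centre stays intact, and the acid is masked in the same pot as its silyl ester.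

Step 17
Reactants: 13; 27
Product: 30 (3R)-3-[(2R,3S,8R)-5-hydroxy-2,3-dimethyl-8-(3-methylbut-2-en-1-yl)-8-[(2R)-5-methyl-2-(prop-1-en-2-yl)hex-4-en-1-yl]-4,7-dioxo-3,4,7,8-tetrahydro-2H-chromen-6-yl]hexanoic acid, via acyclic triketo nitrile silyl enol ether 28 (not isolated), via aminocyclohexadienone triethylsilyl ether 29 (not isolated)
Conditions: 27 (1.2 equiv), Me3SiOTf (10 mol%), CH2Cl2, −78 → 0 °C; volatiles evaporated; KOtBu (4.5 equiv), THF, 0 → 50 °C; then HF·pyridine (excess), pyridine, THF, 0 → 40 °C
Reagents that add atoms: none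
Why: Proposed new method: a [3+3] assembly of ring A in which the nitrile serves as a carboxyl-level electrophile that leaves a leaving group on C-8a: the terminal carbon of diene 27 is first C-acylated by the acid chloride (Mukaiyama-type acylation, the known behaviour of 1,3-bis(silyloxy)dienes towards acid chlorides, forming C-6–C-7), then KOtBu removes the trimethylsilyl groups and the central carbon of the triketone dianion adds to the nitrile (6-exo-dig Thorpe-type closure of ring A, forming C-4a–C-8a; closest known reaction: base-mediated cyclisation of 5-oxonitriles to 3-aminocyclohex-2-enones). Ring B then closes when HF·pyridine frees the C-2 hydroxyl, which adds to the protonated vinylogous amide at C-8a and expels ammonia (6-endo-trig addition–elimination, the known conversion of δ-hydroxy-β-enaminones into 2,3-dihydropyran-4-ones). No new stereocentre is formed: C-8 is quaternary and cannot epimerise, the C-2–O bond is never broken (retention, so the syn-aldol unit gives the cis-2,3-dimethyl pattern), C-3 is protected because its ketone is held as an enolate or vinylogous amide, and the side-chain centre is not acidic. The step needs site selectivity in the acylation (terminal over central diene carbon, acid chloride over nitrile, secured by the higher nucleophilicity of the diene terminus and the far higher electrophilicity of the acid chloride), C- over O-attack on the nitrile (the C-adduct is the thermodynamic sink under equilibrating base), and ring-B fusion at C-8a rather than C-5, secured because only C-8a carries a nitrogen that is activated by protonation and leaves irreversibly as ammonium.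

## Compound list

1 | (4S)-4-benzyl-1,3-oxazolidin-2-one | O=C1OC[C@H](Cc2ccccc2)N1 | starting material
2 | 3-methylbut-2-enoyl chloride | CC(C)=CC(=O)Cl | starting material
3 | (4S)-4-benzyl-3-(3-methylbut-2-enoyl)-1,3-oxazolidin-2-one | CC(C)=CC(=O)N1C(=O)OC[C@@H]1Cc1ccccc1 | intermediate
4 | 1-bromo-3-methylbut-2-ene | CC(C)=CCBr | starting material
5 | (4S)-4-benzyl-3-[(2S)-5-methyl-2-(prop-1-en-2-yl)hex-4-enoyl]-1,3-oxazolidin-2-one | C=C(C)[C@H](CC=C(C)C)C(=O)N1C(=O)OC[C@@H]1Cc1ccccc1 | intermediate
6 | (2S)-5-methyl-2-(prop-1-en-2-yl)hex-4-en-1-ol | C=C(C)[C@H](CC=C(C)C)CO | intermediate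
7 | (3S)-3-(iodomethyl)-2,6-dimethylhepta-1,5-diene | C=C(C)[C@H](CC=C(C)C)CI | intermediate
8 | tert-butyl 2-cyanoacetate | N#CCC(=O)OC(C)(C)C | starting material
9 | tert-butyl (4R)-2-cyano-7-methyl-4-(prop-1-en-2-yl)oct-6-enoate (C-2 epimers) | C=C(C)[C@H](CC=C(C)C)CC(C#N)C(=O)OC(C)(C)C | intermediate
10 | tert-butyl (2R,4R)-2-cyano-7-methyl-2-(3-methylbut-2-en-1-yl)-4-(prop-1-en-2-yl)oct-6-enoate | C=C(C)[C@H](CC=C(C)C)C[C@@](C#N)(CC=C(C)C)C(=O)OC(C)(C)C | intermediate
11 | trimethylsilyl (2R,4R)-2-cyano-7-methyl-2-(3-methylbut-2-en-1-yl)-4-(prop-1-en-2-yl)oct-6-enoate | C=C(C)[C@H](CC=C(C)C)C[C@@](C#N)(CC=C(C)C)C(=O)O[Si](C)(C)C | intermediate (not isolated)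
12 | (2R,4R)-2-cyano-7-methyl-2-(3-methylbut-2-en-1-yl)-4-(prop-1-en-2-yl)oct-6-enoic acid | C=C(C)[C@H](CC=C(C)C)C[C@@](C#N)(CC=C(C)C)C(=O)O | intermediate
13 | (2R,4R)-2-cyano-7-methyl-2-(3-methylbut-2-en-1-yl)-4-(prop-1-en-2-yl)oct-6-enoyl chloride | C=C(C)[C@H](CC=C(C)C)C[C@@](C#N)(CC=C(C)C)C(=O)Cl | intermediate
14 | (4S)-4-benzyl-3-propanoyl-1,3-oxazolidin-2-one | CCC(=O)N1C(=O)OC[C@@H]1Cc1ccccc1 | starting material
15 | acetaldehyde | CC=O | starting material
16 | (4S)-4-benzyl-3-[(2S,3R)-3-hydroxy-2-methylbutanoyl]-1,3-oxazolidin-2-one | O[C@H](C)[C@H](C)C(=O)N1C(=O)OC[C@@H]1Cc1ccccc1 | intermediate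
17 | (2S,3R)-3-hydroxy-N-methoxy-N,2-dimethylbutanamide | O[C@H](C)[C@H](C)C(=O)N(C)OC | intermediate
18 | (2S,3R)-N-methoxy-N,2-dimethyl-3-[(triethylsilyl)oxy]butanamide | CC[Si](CC)(CC)O[C@H](C)[C@H](C)C(=O)N(C)OC | intermediate
19 | (3S,4R)-3-methyl-4-[(triethylsilyl)oxy]pentan-2-one | CC[Si](CC)(CC)O[C@H](C)[C@H](C)C(C)=O | intermediate
20 | 4-propyloxane-2,6-dione | CCCC1CC(=O)OC(=O)C1 | starting material
21 | benzyl alcohol | OCc1ccccc1 | starting material
22 | (3S)-3-[2-(benzyloxy)-2-oxoethyl]hexanoic acid | OC(=O)C[C@H](CCC)CC(=O)OCc1ccccc1 | intermediate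
23 | benzyl (3S)-3-[2-(1H-imidazol-1-yl)-2-oxoethyl]hexanoate | O=C(C[C@H](CCC)CC(=O)OCc1ccccc1)n1ccnc1 | intermediate (not isolated)
24 | benzyl (3S,8S,9R)-8-methyl-5,7-dioxo-3-propyl-9-[(triethylsilyl)oxy]decanoate | CC[Si](CC)(CC)O[C@H](C)[C@H](C)C(=O)CC(=O)C[C@H](CCC)CC(=O)OCc1ccccc1 | intermediate
25 | (3S,8S,9R)-8-methyl-5,7-dioxo-3-propyl-9-[(triethylsilyl)oxy]decanoic acid | CC[Si](CC)(CC)O[C@H](C)[C@H](C)C(=O)CC(=O)C[C@H](CCC)CC(=O)O | intermediate
26 | trimethylsilyl (3S,8S,9R)-8-methyl-5-oxo-3-propyl-9-[(triethylsilyl)oxy]-7-[(trimethylsilyl)oxy]dec-6-enoate (drawn as one of two silyl-enol regioisomers) | CC[Si](CC)(CC)O[C@H](C)[C@H](C)C(O[Si](C)(C)C)=CC(=O)C[C@H](CCC)CC(=O)O[Si](C)(C)C | intermediate (not isolated)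
27 | trimethylsilyl (3R,8S,9R)-8-methyl-3-propyl-9-[(triethylsilyl)oxy]-5,7-bis[(trimethylsilyl)oxy]deca-4,6-dienoate | CC[Si](CC)(CC)O[C@H](C)[C@H](C)C(O[Si](C)(C)C)=CC(O[Si](C)(C)C)=C[C@H](CCC)CC(=O)O[Si](C)(C)C | intermediate
28 | acyclic C-acylation product: silyl enol ether of the 1,3,5-triketo nitrile, trimethylsilyl ester (epimers at the acylated carbon) | C=C(C)[C@H](CC=C(C)C)C[C@@](C#N)(CC=C(C)C)C(=O)C([C@H](CCC)CC(=O)O[Si](C)(C)C)C(=O)C=C(O[Si](C)(C)C)[C@@H](C)[C@@H](C)O[Si](CC)(CC)CC | intermediate (not isolated)
29 | (3R)-3-[(5R)-4-amino-2-hydroxy-5-(3-methylbut-2-en-1-yl)-5-[(2R)-5-methyl-2-(prop-1-en-2-yl)hex-4-en-1-yl]-3-{(2S,3R)-2-methyl-3-[(triethylsilyl)oxy]butanoyl}-6-oxocyclohexa-1,3-dien-1-yl]hexanoic acid (potassium salt in the flask) | C=C(C)[C@H](CC=C(C)C)C[C@@]1(CC=C(C)C)C(=O)C([C@H](CCC)CC(=O)O)=C(O)C(C(=O)[C@@H](C)[C@@H](C)O[Si](CC)(CC)CC)=C1N | intermediate (not isolated)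
30 | (3R)-3-[(2R,3S,8R)-5-hydroxy-2,3-dimethyl-8-(3-methylbut-2-en-1-yl)-8-[(2R)-5-methyl-2-(prop-1-en-2-yl)hex-4-en-1-yl]-4,7-dioxo-3,4,7,8-tetrahydro-2H-chromen-6-yl]hexanoic acid | C=C(C)[C@H](CC=C(C)C)C[C@@]1(CC=C(C)C)C(=O)C([C@H](CCC)CC(=O)O)=C(O)C2=C1O[C@H](C)[C@H](C)C2=O | target

## Step count and risks

Total step count: 17
Longest linear sequence: 9 steps (steps 1 to 8, then step 17)

Steps most likely to fail:

1. Step 17. Acylation at the hindered diene terminus may be slow, so that O-acylation or attack through the central carbon competes. The addition to the neopentyl-type nitrile may stall. Premature hydrolysis of the vinylogous amide would remove the control over ring-B fusion. The fallback uses known reactions only and replaces the one-pot acylation cascade by an aldol and oxidation sequence with isolated intermediates. It sets out from 13 and 27. The acid chloride is reduced with LiAlH(OtBu)3 (THF, −78 °C) to the aldehyde (2R,4R)-2-formyl-7-methyl-2-(3-methylbut-2-en-1-yl)-4-(prop-1-en-2-yl)oct-6-enenitrile F1. A vinylogous Mukaiyama aldol addition of 27 to F1 (BF3·OEt2, CH2Cl2, −78 °C, mild acidic work-up) should give the δ-hydroxy-β-diketone acid F2. Dess–Martin periodinane (NaHCO3, CH2Cl2) should oxidise it to the triketo nitrile acid F3. KOtBu in THF then closes ring A and the route is rejoined at 29, which is isolated and treated with HF·pyridine in a separate operation to reach 30.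

2. Step 6. Facial selectivity may be poor, because the catalyst must override the neighbouring lavandulyl centre and the two alkyl groups on the prochiral carbon are similar in size. The fallback replaces catalyst control by separation of diastereomers. It sets out from 9. Prenylation with 4 under achiral conditions (K2CO3, DMF, 25 °C) gives the tert-butyl ester as both C-2 epimers F4. Because the lavandulyl centre is already in place these are diastereomers, and they are separated by preparative chromatography. The (2R,4R) isomer is 10, where the route is rejoined.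

3. Step 16. Deprotonation may occur on the wrong side of the diketone, at the methine next to the silyloxy carbon, which would scramble the C-3 methyl centre or expel the silyloxy group. The labile diene may also hydrolyse during handling. The fallback uses a polyanion instead of a silyl diene. It sets out from 25. LiN(iPr)2 (3.3 equiv, THF, −78 → 0 °C, equilibrating conditions that favour the less substituted terminal carbanion) gives the trilithium carboxylate dienediolate F5. F5 is acylated at its terminal carbon by 13 at −78 °C. After addition of LiN(SiMe3)2 and warming, the triketone dianion closes onto the nitrile and the route is rejoined at 29, which is isolated and then needs only the HF·pyridine treatment.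

Further compounds
F1 | step 17 | (2R,4R)-2-formyl-7-methyl-2-(3-methylbut-2-en-1-yl)-4-(prop-1-en-2-yl)oct-6-enenitrile | C=C(C)[C@H](CC=C(C)C)C[C@@](C#N)(CC=C(C)C)C=O
F2 | step 17 | δ-hydroxy-β-diketone acid from the aldol addition (triethylsilyl ether, free acid, mixture at the two new centres) | C=C(C)[C@H](CC=C(C)C)C[C@@](C#N)(CC=C(C)C)C(O)C([C@H](CCC)CC(=O)O)C(=O)CC(=O)[C@@H](C)[C@@H](C)O[Si](CC)(CC)CC
F3 | step 17 | acyclic 1,3,5-triketo nitrile acid (triethylsilyl ether, epimers at the carbon between the ketones) | C=C(C)[C@H](CC=C(C)C)C[C@@](C#N)(CC=C(C)C)C(=O)C([C@H](CCC)CC(=O)O)C(=O)CC(=O)[C@@H](C)[C@@H](C)O[Si](CC)(CC)CC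
F4 | step 6 | tert-butyl (4R)-2-cyano-7-methyl-2-(3-methylbut-2-en-1-yl)-4-(prop-1-en-2-yl)oct-6-enoate, both C-2 epimers | C=C(C)[C@H](CC=C(C)C)CC(C#N)(CC=C(C)C)C(=O)OC(C)(C)C
F5 | step 16 | trilithium carboxylate dienediolate of 25 | [Li+].[Li+].[Li+].CC[Si](CC)(CC)O[C@H](C)[C@H](C)C([O-])=CC([O-])=C[C@H](CCC)CC(=O)[O-]
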